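**Plan**

1. Numbering: the side chain runs from C1' (the CH2 on the quinone ring) to C32'. The quinone ring is carried as its 1,4-dimethoxynaphthalene and unveiled in the last step.
2. Retrosynthetic cuts, in order: C10'–C11' (union of the halves), then C4'–C5' and C24'–C25' (allyl–alkyl bonds), C12'–C13' (allyl sulfone plus epoxide), and aryl–C1'.
3. Enabling feature: C11' is a methyl-bearing CH flanked only by the CH2 groups C10' and C12'. It can therefore be carried as an unhindered (R)-methylcarbinyl tosylate and substituted with inversion by the primary C10' Grignard carbon, so one copper-catalysed event joins the C25 and C28 halves and fixes C11'.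
4. Forward order: fragment 1 (steps 1–8: arene, prenylation, E-allylic bromide, C4'–C5' coupling); fragment 2 (steps 9–18: farnesyl sulfone, C12'–C13', terminal oxidation, C24'–C25', tosylate); union (step 19); quinone release (step 20).
5. Stereochemistry: C7' and C27' both come from (S)-citronellyl bromide; C11' comes from (R)-propylene oxide and is inverted in step 19.
6. Alkene geometry: the 14'E and 18'E alkenes come from (2E,6E)-farnesyl bromide; the 2'E and 22'E alkenes come from E-selective SeO2 oxidation of isopropylidene groups.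

Key step: step 19

Remark: sulfones 21 and 22 are carried as mixtures of epimers at the sulfonyl-bearing carbon, because that centre is erased in step 13.

**Fragment 1 (C1'–C10' with the masked quinone)**

Step 1
Reactants: 1 menadione (2-methylnaphthalene-1,4-dione)
Product: 3 1,4-dimethoxy-2-methylnaphthalene, via menadiol 2 (not isolated)
Conditions: Na2S2O4, EtOAc/H2O, rt; then Me2SO4, KOH, Bu4NBr (cat.), THF/H2O, 0 °C → rt, N2
Reagents that add atoms: dimethyl sulfate COS(=O)(=O)OC
Why: Dithionite reduction of the quinone followed by double Williamson O-methylation of the hydroquinone masks the quinone as a Grignard-stable bis-methyl ether; no stereocentre is involved.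

Step 2
Reactants: 3 1,4-dimethoxy-2-methylnaphthalene
Product: 4 2-bromo-1,4-dimethoxy-3-methylnaphthalene
Conditions: Br2, CH2Cl2, 0 °C
Reagents that add atoms: bromine BrBr
Why: Electrophilic aromatic bromination should go to C3, the only unsubstituted position of the ring that carries both methoxy groups.

Step 3
Reactants: 4 2-bromo-1,4-dimethoxy-3-methylnaphthalene; 5 prenyl bromide (1-bromo-3-methylbut-2-ene)
Product: 7 1,4-dimethoxy-2-methyl-3-(3-methylbut-2-en-1-yl)naphthalene, via aryl Grignard reagent 6 (not isolated)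
Conditions: Mg, THF, reflux; then 5, CuBr·SMe2 (5 mol%), THF, −20 → 0 °C
Reagents that add atoms: none
Why: Magnesium insertion gives the aryl Grignard reagent, and copper-catalysed allylic substitution at the primary carbon of prenyl bromide (the SN2' path would create a hindered quaternary benzylic carbon) installs C1'–C3'.

Step 4
Reactants: 7 1,4-dimethoxy-2-methyl-3-(3-methylbut-2-en-1-yl)naphthalene
Product: 8 (E)-4-(1,4-dimethoxy-3-methylnaphthalen-2-yl)-2-methylbut-2-en-1-ol
Conditions: SeO2 (0.3 equiv), t-BuOOH, salicylic acid (cat.), CH2Cl2, 0 °C → rt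
Reagents that add atoms: SeO2 O=[Se]=O (oxygen donor), tert-butyl hydroperoxide CC(C)(C)OO (restores the donor)
Why: Riley-type allylic oxidation (ene reaction, then [2,3]-sigmatropic shift of the allylseleninic acid) attacks the more substituted alkene terminus at the methyl trans to the chain, which should set the 2'E geometry and provide the C4' oxygen.

Step 5
Reactants: 8 (E)-4-(1,4-dimethoxy-3-methylnaphthalen-2-yl)-2-methylbut-2-en-1-ol
Product: 9 2-[(E)-4-bromo-3-methylbut-2-en-1-yl]-1,4-dimethoxy-3-methylnaphthalene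
Conditions: CBr4, PPh3, CH2Cl2, 0 °C
Reagents that add atoms: carbon tetrabromide BrC(Br)(Br)Br
Why: The Appel reaction converts the primary allylic alcohol into the bromide under neutral conditions and should cause no allylic transposition or E/Z change.

Step 6
Reactants: 10 (S)-citronellyl bromide [(S)-8-bromo-2,6-dimethyloct-2-ene]
Product: 12 (S)-6-bromo-4-methylhexan-1-ol, via bromo aldehyde 11 (not isolated)
Conditions: O3, CH2Cl2/MeOH, −78 °C; then NaBH4, −78 °C → rt
Reagents that add atoms: ozone [O-][O+]=O
Why: Ozonolysis (Criegee mechanism) cleaves the single alkene and NaBH4 reduces the peroxidic intermediates and the aldehyde to the primary alcohol; the stereocentre (future C7') comes unchanged from the chiral pool and the primary bromide is inert.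

Step 7
Reactants: 12 (S)-6-bromo-4-methylhexan-1-ol
Product: 13 (S)-1-bromo-6-chloro-3-methylhexane
Conditions: PPh3, N-chlorosuccinimide, THF, 0 °C → rt
Reagents that add atoms: N-chlorosuccinimide O=C1CCC(=O)N1Cl
Why: Appel-type chlorination (chlorophosphonium activation, SN2 at the primary carbinol) gives a bromide/chloride pair that magnesium can tell apart, so no protecting group is needed.

Step 8
Reactants: 13 (S)-1-bromo-6-chloro-3-methylhexane; 9 2-[(E)-4-bromo-3-methylbut-2-en-1-yl]-1,4-dimethoxy-3-methylnaphthalene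
Product: 15 2-[(2E,7R)-10-chloro-3,7-dimethyldec-2-en-1-yl]-1,4-dimethoxy-3-methylnaphthalene, via chloroalkyl Grignard reagent 14 (not isolated)
Conditions: Mg, THF, 0 °C → rt (13 → 14); then 9, Li2CuCl4 (3 mol%), THF, −78 → 0 °C
Reagents that add atoms: none
Why: Magnesium inserts selectively into the C–Br bond, and the Li2CuCl4-catalysed Grignard–allylic bromide coupling (SN2 regiochemistry, alkene geometry retained) forms C4'–C5' while the primary chloride stays untouched.

**Fragment 2 (C11'–C32')**

Step 9
Reactants: 10 (S)-citronellyl bromide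
Product: 16 (S)-1-bromo-3,7-dimethyloctane
Conditions: H2 (1 atm), PtO2 (cat.), EtOAc, rt
Reagents that add atoms: none
Why: Heterogeneous catalytic hydrogenation saturates the trisubstituted alkene without hydrogenolysis of the primary C–Br bond under neutral conditions; the stereocentre (future C27') is untouched.

Step 10
Reactants: 17 (2E,6E)-farnesyl bromide [(2E,6E)-1-bromo-3,7,11-trimethyldodeca-2,6,10-triene]
Product: 18 (2E,6E)-farnesyl phenyl sulfone
Conditions: PhSO2Na, DMF, rt
Reagents that add atoms: sodium benzenesulfinate [Na+].[O-]S(=O)c1ccccc1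
Why: SN2 S-alkylation of the sulfinate at the primary allylic carbon gives the allylic sulfone with both E-alkenes retained.

Step 11
Reactants: 18 (2E,6E)-farnesyl phenyl sulfone; 19 (R)-propylene oxide [(R)-2-methyloxirane]
Product: 21 (2R,5E,9E)-6,10,14-trimethyl-4-(phenylsulfonyl)pentadeca-5,9,13-trien-2-ol (both C4 epimers), via lithiated sulfone 20 (not isolated)
Conditions: n-BuLi, THF/DMPU, −78 °C; then 19, −78 → 0 °C; H2O quench
Reagents that add atoms: none
Why: α-Lithiation of the allylic sulfone and regioselective SN2 opening of the epoxide at its CH2 terminus forms C12'–C13' and brings in the carbinol stereocentre of the chiral-pool epoxide unchanged (R).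

Step 12
Reactants: 21 hydroxy sulfone
Product: 22 tert-butyldimethyl{[(2R,5E,9E)-6,10,14-trimethyl-4-(phenylsulfonyl)pentadeca-5,9,13-trien-2-yl]oxy}silane (both C4 epimers)
Conditions: TBSCl, imidazole, DMF, rt
Reagents that add atoms: tert-butyldimethylsilyl chloride CC(C)(C)[Si](C)(C)Cl
Why: Standard imidazole-promoted silylation protects the secondary alcohol for the oxidation and organometallic steps that follow.

Step 13
Reactants: 22 silyl ether sulfone
Product: 23 tert-butyldimethyl{[(2R,5E,9E)-6,10,14-trimethylpentadeca-5,9,13-trien-2-yl]oxy}silane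
Conditions: PdCl2(dppp) (5 mol%), LiBHEt3, THF, 0 °C
Reagents that add atoms: none
Why: Palladium-catalysed reductive desulfonylation (ionisation to a π-allyl complex of divalent palladium, hydride delivery to the less substituted terminus) should remove the sulfone without alkene migration or E/Z loss.

Step 14
Reactants: 23 silyl ether triene
Product: 24 (2E,6E,10E,14R)-14-[(tert-butyldimethylsilyl)oxy]-2,6,10-trimethylpentadeca-2,6,10-trien-1-ol
Conditions: SeO2 (0.3 equiv), t-BuOOH, salicylic acid (cat.), CH2Cl2, 0 °C → rt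
Reagents that add atoms: SeO2 O=[Se]=O (oxygen donor), tert-butyl hydroperoxide CC(C)(C)OO (restores the donor)
Why: Riley-type allylic oxidation is expected to favour the terminal isopropylidene (the most accessible alkene) and its methyl trans to the chain, giving the allylic alcohol with the future 22'E geometry.

Step 15
Reactants: 24 allylic alcohol
Product: 25 {[(2R,5E,9E,13E)-15-bromo-6,10,14-trimethylpentadeca-5,9,13-trien-2-yl]oxy}(tert-butyl)dimethylsilane
Conditions: CBr4, PPh3, CH2Cl2, −20 → 0 °C
Reagents that add atoms: carbon tetrabromide BrC(Br)(Br)Br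
Why: The Appel reaction gives the primary allylic bromide without transposition, and the silyl ether is stable under the neutral conditions.

Step 16
Reactants: 16 (S)-1-bromo-3,7-dimethyloctane; 25 allylic bromide
Product: 27 tert-butyldimethyl{[(2R,5E,9E,13E,18S)-6,10,14,18,22-pentamethyltricosa-5,9,13-trien-2-yl]oxy}silane, via dimethyloctyl Grignard reagent 26 (not isolated)
Conditions: Mg, THF, rt (16 → 26); then 25, Li2CuCl4 (3 mol%), THF, −78 → 0 °C
Reagents that add atoms: none
Why: Li2CuCl4-catalysed coupling of the primary alkyl Grignard reagent at the primary allylic carbon (SN2 regiochemistry, geometry retained) forms C24'–C25' and brings in the C27' stereocentre from the chiral pool.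

Step 17
Reactants: 27 silyl ether
Product: 28 (2R,5E,9E,13E,18S)-6,10,14,18,22-pentamethyltricosa-5,9,13-trien-2-ol
Conditions: Bu4NF, THF, rt
Reagents that add atoms: none
Why: Fluoride-mediated desilylation liberates the (R)-carbinol, and nothing else in the molecule reacts with fluoride.

Step 18
Reactants: 28 secondary alcohol
Product: 29 (2R,5E,9E,13E,18S)-6,10,14,18,22-pentamethyltricosa-5,9,13-trien-2-yl 4-methylbenzenesulfonate
Conditions: TsCl, pyridine, DMAP (cat.), CH2Cl2, 0 °C → rt
Reagents that add atoms: 4-toluenesulfonyl chloride Cc1ccc(cc1)S(=O)(=O)Cl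
Why: O-Sulfonylation occurs with retention at carbon and gives the (R)-tosylate as the electrophile for the union.

**Union and quinone release**

Step 19
Reactants: 15 2-[(2E,7R)-10-chloro-3,7-dimethyldec-2-en-1-yl]-1,4-dimethoxy-3-methylnaphthalene; 29 (R)-tosylate
Product: 31 1,4-dimethoxy-2-methyl-3-[(2E,7S,11R,14E,18E,22E,27S)-3,7,11,15,19,23,27,31-octamethyldotriaconta-2,14,18,22-tetraen-1-yl]naphthalene, via left-half Grignard reagent 30 (not isolated)
Conditions: Mg (activated with 1,2-dibromoethane), THF, 60 °C (15 → 30, 1.5 equiv); then 29, CuI (10 mol%), TMEDA (20 mol%), LiOMe (1 equiv), THF, 0 °C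
Reagents that add atoms: none
Why: Grignard reagent 30 transmetalates to copper and, with LiOMe and TMEDA, forms an electron-rich alkyl cuprate of monovalent copper that attacks the C–O σ* orbital of the secondary tosylate from the rear; the resulting dialkyl species of trivalent copper reductively eliminates to form the C10'–C11' bond. The closest known reaction type is the copper-catalysed cross-coupling of unactivated secondary alkyl tosylates with alkyl Grignard reagents, which runs with inversion. No ring is closed. The one new stereocentre, C11', is controlled by the (R)-carbinol carbon of 29 (from (R)-propylene oxide) and is inverted; because the substituent priorities change, the descriptor reads R before and after. The step needs substitution to beat E2 elimination and any racemising single-electron path: the electrophilic carbon is a methylcarbinyl centre flanked by CH2 groups (the least hindered secondary class), the nucleophilic carbon C10' is primary and three CH2 groups from the C7' branch, and the alkenes are trisubstituted and too remote to take part. The quinone is masked as its bis-methyl ether so the Grignard reagent is tolerated.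

Step 20
Reactants: 31 coupled dimethoxynaphthalene
Product: 32 2-methyl-3-[(2E,7S,11R,14E,18E,22E,27S)-3,7,11,15,19,23,27,31-octamethyldotriaconta-2,14,18,22-tetraen-1-yl]naphthalene-1,4-dione (CNP0311749.1)
Conditions: (NH4)2Ce(NO3)6 (2.5 equiv), MeCN/CH2Cl2/H2O, 0 °C
Reagents that add atoms: water O
Why: Oxidative demethylation by tetravalent cerium (arene radical cation, ipso attack of water, loss of methanol) unveils the quinone, and the isolated trisubstituted alkenes and sp3 stereocentres should not be affected under these brief, cold conditions.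

**Compound list**

1 | menadione (2-methylnaphthalene-1,4-dione) | CC1=CC(=O)c2ccccc2C1=O | starting material
2 | menadiol (2-methylnaphthalene-1,4-diol) | Cc1cc(O)c2ccccc2c1O | intermediate
3 | 1,4-dimethoxy-2-methylnaphthalene | COc1c(C)cc(OC)c2ccccc12 | intermediate
4 | 2-bromo-1,4-dimethoxy-3-methylnaphthalene | COc1c(C)c(Br)c(OC)c2ccccc12 | intermediate
5 | prenyl bromide (1-bromo-3-methylbut-2-ene) | CC(C)=CCBr | starting material
6 | (1,4-dimethoxy-3-methylnaphthalen-2-yl)magnesium bromide | COc1c(C)c([Mg]Br)c(OC)c2ccccc12 | intermediate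
7 | 1,4-dimethoxy-2-methyl-3-(3-methylbut-2-en-1-yl)naphthalene | COc1c(C)c(CC=C(C)C)c(OC)c2ccccc12 | intermediate
8 | (E)-4-(1,4-dimethoxy-3-methylnaphthalen-2-yl)-2-methylbut-2-en-1-ol | COc1c(C)c(C/C=C(\C)CO)c(OC)c2ccccc12 | intermediate
9 | 2-[(E)-4-bromo-3-methylbut-2-en-1-yl]-1,4-dimethoxy-3-methylnaphthalene | COc1c(C)c(C/C=C(\C)CBr)c(OC)c2ccccc12 | intermediate
10 | (S)-citronellyl bromide [(S)-8-bromo-2,6-dimethyloct-2-ene] | BrCC[C@@H](C)CCC=C(C)C | starting material
11 | (S)-6-bromo-4-methylhexanal | BrCC[C@@H](C)CCC=O | intermediate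
12 | (S)-6-bromo-4-methylhexan-1-ol | BrCC[C@@H](C)CCCO | intermediate
13 | (S)-1-bromo-6-chloro-3-methylhexane | BrCC[C@@H](C)CCCCl | intermediate
14 | [(S)-6-chloro-3-methylhexyl]magnesium bromide | Br[Mg]CC[C@@H](C)CCCCl | intermediate
15 | 2-[(2E,7R)-10-chloro-3,7-dimethyldec-2-en-1-yl]-1,4-dimethoxy-3-methylnaphthalene | COc1c(C)c(C/C=C(\C)CCC[C@@H](C)CCCCl)c(OC)c2ccccc12 | intermediate
16 | (S)-1-bromo-3,7-dimethyloctane | BrCC[C@@H](C)CCCC(C)C | intermediate
17 | (2E,6E)-farnesyl bromide [(2E,6E)-1-bromo-3,7,11-trimethyldodeca-2,6,10-triene] | BrC/C=C(\C)CC/C=C(\C)CCC=C(C)C | starting material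
18 | (2E,6E)-farnesyl phenyl sulfone | O=S(=O)(C/C=C(\C)CC/C=C(\C)CCC=C(C)C)c1ccccc1 | intermediate
19 | (R)-propylene oxide [(R)-2-methyloxirane] | C[C@@H]1CO1 | starting material
20 | 1-lithio-(2E,6E)-farnesyl phenyl sulfone | [Li]C(/C=C(\C)CC/C=C(\C)CCC=C(C)C)S(=O)(=O)c1ccccc1 | intermediate
21 | (2R,5E,9E)-6,10,14-trimethyl-4-(phenylsulfonyl)pentadeca-5,9,13-trien-2-ol (both C4 epimers) | C[C@@H](O)CC(/C=C(\C)CC/C=C(\C)CCC=C(C)C)S(=O)(=O)c1ccccc1 | intermediate
22 | tert-butyldimethyl{[(2R,5E,9E)-6,10,14-trimethyl-4-(phenylsulfonyl)pentadeca-5,9,13-trien-2-yl]oxy}silane (both C4 epimers) | C[C@@H](O[Si](C)(C)C(C)(C)C)CC(/C=C(\C)CC/C=C(\C)CCC=C(C)C)S(=O)(=O)c1ccccc1 | intermediate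
23 | tert-butyldimethyl{[(2R,5E,9E)-6,10,14-trimethylpentadeca-5,9,13-trien-2-yl]oxy}silane | C[C@@H](O[Si](C)(C)C(C)(C)C)CC/C=C(\C)CC/C=C(\C)CCC=C(C)C | intermediate
24 | (2E,6E,10E,14R)-14-[(tert-butyldimethylsilyl)oxy]-2,6,10-trimethylpentadeca-2,6,10-trien-1-ol | C[C@@H](O[Si](C)(C)C(C)(C)C)CC/C=C(\C)CC/C=C(\C)CC/C=C(\C)CO | intermediate
25 | {[(2R,5E,9E,13E)-15-bromo-6,10,14-trimethylpentadeca-5,9,13-trien-2-yl]oxy}(tert-butyl)dimethylsilane | C[C@@H](O[Si](C)(C)C(C)(C)C)CC/C=C(\C)CC/C=C(\C)CC/C=C(\C)CBr | intermediate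
26 | [(S)-3,7-dimethyloctyl]magnesium bromide | Br[Mg]CC[C@@H](C)CCCC(C)C | intermediate
27 | tert-butyldimethyl{[(2R,5E,9E,13E,18S)-6,10,14,18,22-pentamethyltricosa-5,9,13-trien-2-yl]oxy}silane | C[C@@H](O[Si](C)(C)C(C)(C)C)CC/C=C(\C)CC/C=C(\C)CC/C=C(\C)CCC[C@@H](C)CCCC(C)C | intermediate
28 | (2R,5E,9E,13E,18S)-6,10,14,18,22-pentamethyltricosa-5,9,13-trien-2-ol | C[C@@H](O)CC/C=C(\C)CC/C=C(\C)CC/C=C(\C)CCC[C@@H](C)CCCC(C)C | intermediate
29 | (2R,5E,9E,13E,18S)-6,10,14,18,22-pentamethyltricosa-5,9,13-trien-2-yl 4-methylbenzenesulfonate | C[C@@H](OS(=O)(=O)c1ccc(C)cc1)CC/C=C(\C)CC/C=C(\C)CC/C=C(\C)CCC[C@@H](C)CCCC(C)C | intermediate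
30 | [(4R,8E)-10-(1,4-dimethoxy-3-methylnaphthalen-2-yl)-4,8-dimethyldec-8-en-1-yl]magnesium chloride | COc1c(C)c(C/C=C(\C)CCC[C@@H](C)CCC[Mg]Cl)c(OC)c2ccccc12 | intermediate
31 | 1,4-dimethoxy-2-methyl-3-[(2E,7S,11R,14E,18E,22E,27S)-3,7,11,15,19,23,27,31-octamethyldotriaconta-2,14,18,22-tetraen-1-yl]naphthalene | COc1c(C)c(C/C=C(\C)CCC[C@@H](C)CCC[C@@H](C)CC/C=C(\C)CC/C=C(\C)CC/C=C(\C)CCC[C@@H](C)CCCC(C)C)c(OC)c2ccccc12 | intermediate
32 | 2-methyl-3-[(2E,7S,11R,14E,18E,22E,27S)-3,7,11,15,19,23,27,31-octamethyldotriaconta-2,14,18,22-tetraen-1-yl]naphthalene-1,4-dione (CNP0311749.1) | CC1=C(C/C=C(\C)CCC[C@@H](C)CCC[C@@H](C)CC/C=C(\C)CC/C=C(\C)CC/C=C(\C)CCC[C@@H](C)CCCC(C)C)C(=O)c2ccccc2C1=O | target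

**Step count and risks**

Total step count: 20. Longest linear sequence: 11 steps (steps 10–20, from farnesyl bromide 17).

Steps most likely to fail:

Step 19. The basic organometallic may cause E2 elimination of the secondary tosylate instead of substitution, and a competing single-electron path could erode the inversion at C11'. The fallback replaces the copper-catalysed cross-coupling by alkylation of a sulfone-stabilised carbanion followed by reductive desulfonylation; it sets out from 15 and 28 and comes back at 31. Chloride 15 with PhSO2Na and NaI (cat.) in DMF at 80 °C should give 2-[(2E,7R)-3,7-dimethyl-10-(phenylsulfonyl)dec-2-en-1-yl]-1,4-dimethoxy-3-methylnaphthalene F1. Alcohol 28 with Tf2O and 2,6-lutidine in CH2Cl2 at −78 °C should give (2R,5E,9E,13E,18S)-6,10,14,18,22-pentamethyltricosa-5,9,13-trien-2-yl trifluoromethanesulfonate F2, which is used at once. Lithiation of F1 (n-BuLi, THF/DMPU, −78 °C) and addition of F2 should give, by SN2 with inversion at C11', the C10'-phenylsulfonyl derivative of 31 F3 as a mixture of C10' epimers. Na(Hg) amalgam with Na2HPO4 in MeOH/THF should then remove the sulfone and return 31.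

Step 14. Oxidation may spread over the three similar trisubstituted alkenes, and the product may be over-oxidised to the enal. The fallback builds the E-allylic alcohol by terminal alkene cleavage and E-selective olefination; it sets out from 23 and comes back at 24. NBS in aqueous THF at 0 °C should form the terminal bromohydrin (6E,10E,14R)-3-bromo-14-[(tert-butyldimethylsilyl)oxy]-2,6,10-trimethylpentadeca-6,10-dien-2-ol F4 (both C3 epimers), the terminal alkene being the most exposed in a water-rich medium. K2CO3 in MeOH should close it to tert-butyl{[(2R,5E,9E)-12-(3,3-dimethyloxiran-2-yl)-6,10-dimethyldodeca-5,9-dien-2-yl]oxy}dimethylsilane F5. H5IO6 in THF/Et2O at 0 °C should cleave the epoxide to (4E,8E,12R)-12-[(tert-butyldimethylsilyl)oxy]-4,8-dimethyltrideca-4,8-dienal F6. Wittig olefination with ethyl 2-(triphenylphosphoranylidene)propanoate in CH2Cl2 should give ethyl (2E,6E,10E,14R)-14-[(tert-butyldimethylsilyl)oxy]-2,6,10-trimethylpentadeca-2,6,10-trienoate F7, and i-Bu2AlH in CH2Cl2 at −78 °C should reduce it to 24.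

Step 4. Conversion may be low, or the electron-rich arene and its doubly activated ArCH2 position may be oxidised along with, or instead of, the methyl group. The fallback avoids the oxidation by bringing in the oxygenated C5 unit in one allylic substitution; it sets out from 4 (as its Grignard reagent 6) and comes back at 8. CuI-catalysed SN2' opening of 2-methyl-2-vinyloxirane by 6 in THF at −30 °C should give the E-allylic alcohol 8 directly, bypassing 7; the E/Z purity would have to be checked, and no new compound arises (F0).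

Further compounds
F1 | step 19 | 2-[(2E,7R)-3,7-dimethyl-10-(phenylsulfonyl)dec-2-en-1-yl]-1,4-dimethoxy-3-methylnaphthalene | COc1c(C)c(C/C=C(\C)CCC[C@@H](C)CCCS(=O)(=O)c3ccccc3)c(OC)c2ccccc12
F2 | step 19 | (2R,5E,9E,13E,18S)-6,10,14,18,22-pentamethyltricosa-5,9,13-trien-2-yl trifluoromethanesulfonate | C[C@@H](OS(=O)(=O)C(F)(F)F)CC/C=C(\C)CC/C=C(\C)CC/C=C(\C)CCC[C@@H](C)CCCC(C)C
F3 | step 19 | C10'-phenylsulfonyl derivative of 31 (both C10' epimers) | COc1c(C)c(C/C=C(\C)CCC[C@@H](C)CCC(S(=O)(=O)c3ccccc3)[C@@H](C)CC/C=C(\C)CC/C=C(\C)CC/C=C(\C)CCC[C@@H](C)CCCC(C)C)c(OC)c2ccccc12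
F4 | step 14 | (6E,10E,14R)-3-bromo-14-[(tert-butyldimethylsilyl)oxy]-2,6,10-trimethylpentadeca-6,10-dien-2-ol (both C3 epimers) | C[C@@H](O[Si](C)(C)C(C)(C)C)CC/C=C(\C)CC/C=C(\C)CCC(Br)C(C)(C)O
F5 | step 14 | tert-butyl{[(2R,5E,9E)-12-(3,3-dimethyloxiran-2-yl)-6,10-dimethyldodeca-5,9-dien-2-yl]oxy}dimethylsilane | C[C@@H](O[Si](C)(C)C(C)(C)C)CC/C=C(\C)CC/C=C(\C)CCC1OC1(C)C
F6 | step 14 | (4E,8E,12R)-12-[(tert-butyldimethylsilyl)oxy]-4,8-dimethyltrideca-4,8-dienal | C[C@@H](O[Si](C)(C)C(C)(C)C)CC/C=C(\C)CC/C=C(\C)CCC=O
F7 | step 14 | ethyl (2E,6E,10E,14R)-14-[(tert-butyldimethylsilyl)oxy]-2,6,10-trimethylpentadeca-2,6,10-trienoate | C[C@@H](O[Si](C)(C)C(C)(C)C)CC/C=C(\C)CC/C=C(\C)CC/C=C(\C)C(=O)OCC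
F0 | step 4 | none | none
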